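**Retrosynthetic overview**

- Feature: ring B of unit 1 (the 7-methoxyflavone) is a 1,3,4-trisubstituted phenol ring. It carries O on C4', C2 of the chromone on C1' (para to O) and C3 of unit 2 (the 5,7,4'-trihydroxyflavone) on C3' (ortho to O). A 1-substituted 2-silyloxybutadiene and a terminal acceptor alkyne deliver exactly this pattern.
- Endgame: four O–isopropyl bonds (BCl3) and one O–Si bond (fluoride) are cut last. Ring B of unit 1 is then disconnected at C2'–C3' and C1'–C6' (Diels–Alder reaction, DDQ aromatisation) into a flavon-3-yl silyloxydiene and a 2-ethynylchromone.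
- Diene: enol silylation of the 3-(2-oxobut-3-enyl)flavone, which comes from the flavon-3-ylacetaldehyde and a vinyl Grignard reagent. The aldehyde comes from the 3-allylflavone, made from a Baker–Venkataraman diketone by C-allylation and cyclodehydration.
- Alkyne: one-carbon homologation of the chromone-2-carbaldehyde, which comes from the chromone-2-carboxylate, made from a 2-hydroxyacetophenone and diethyl oxalate.
- Ring order: both rings A and ring B of unit 2 are bought. Ring C of unit 2 forms in step 4, ring C of unit 1 in step 10, and ring B of unit 1 last, in step 14.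

Key step: step 14

Assumption: the target SMILES has no stereodescriptor, so no stereocentre has to be set and the hindered C3–C3' axis is treated as configurationally undefined.

**Route**

Step 1
Reactants: 1 2',4',6'-trihydroxyacetophenone
Product: 2 2'-hydroxy-4',6'-diisopropoxyacetophenone
Conditions: iPrBr (2.2 equiv), K2CO3, DMF, 60 °C
Reagents that add atoms: 2-bromopropane CC(C)Br
Why: Williamson ether synthesis in which the 4-OH and one of the two equivalent ortho OH groups are alkylated, while the last OH stays hydrogen-bonded to the acetyl carbonyl and is too poor a nucleophile for the secondary bromide, so alkylation should stop at the diether.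

Step 2
Reactants: 2 2'-hydroxy-4',6'-diisopropoxyacetophenone; 3 4-isopropoxybenzoic acid
Product: 4 2-acetyl-3,5-diisopropoxyphenyl 4-isopropoxybenzoate
Conditions: DCC, DMAP (cat.), CH2Cl2, rt
Reagents that add atoms: none
Why: Steglich esterification, in which DMAP relays the acyl group from the O-acylisourea to the chelated phenol under neutral conditions that leave the ketone and the isopropyl ethers untouched.

Step 3
Reactants: 4 2-acetyl-3,5-diisopropoxyphenyl 4-isopropoxybenzoate
Product: 5 1-(2-hydroxy-4,6-diisopropoxyphenyl)-3-(4-isopropoxyphenyl)propane-1,3-dione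
Conditions: KOH, pyridine, 50 °C; then 10% aq. AcOH
Reagents that add atoms: none
Why: Baker–Venkataraman rearrangement, in which the methyl ketone enolate attacks the neighbouring aryl ester through a six-membered transition state and the O-to-C acyl shift is driven by formation of the stabilised diketonate and phenoxide.

Step 4
Reactants: 5 1-(2-hydroxy-4,6-diisopropoxyphenyl)-3-(4-isopropoxyphenyl)propane-1,3-dione
Product: 7 3-allyl-5,7,4'-triisopropoxyflavone, via C-allyl diketone 6 (not isolated)
Conditions: allyl methyl carbonate (1.05 equiv), Pd(PPh3)4 (5 mol %), THF, rt; solvent switch, p-TsOH·H2O (cat.), toluene, 110 °C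
Reagents that add atoms: allyl methyl carbonate C=CCOC(=O)OC
Why: Tsuji–Trost allylation followed by acid cyclodehydration, in which the soft diketonate attacks the π-allyl complex of divalent palladium irreversibly at carbon whereas phenol O-allylation is reversible, and p-TsOH then closes ring C of unit 2 by addition of the phenol to the aroyl carbonyl and loss of water, which also erases the racemic stereocentre of 6.

Step 5
Reactants: 7 3-allyl-5,7,4'-triisopropoxyflavone
Product: 9 (5,7,4'-triisopropoxyflavon-3-yl)acetaldehyde, via diol 8 (not isolated)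
Conditions: OsO4 (2 mol %), NaIO4, 2,6-lutidine, dioxane–H2O, rt
Reagents that add atoms: osmium tetroxide O=[Os](=O)(=O)=O (catalytic oxygen carrier); NaIO4 [Na+].[O-]I(=O)(=O)=O (terminal oxygen source)
Why: Lemieux–Johnson oxidation, in which OsO4 dihydroxylates only the unhindered terminal alkene (the tetrasubstituted, acceptor-conjugated C2=C3 bond is inert and the carbinol centre of 8 is racemic and transient) and periodate cleaves the diol in the flask.

Step 6
Reactants: 9 (5,7,4'-triisopropoxyflavon-3-yl)acetaldehyde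
Product: 10 rac-3-(2-hydroxybut-3-en-1-yl)-5,7,4'-triisopropoxyflavone
Conditions: CH2=CHMgBr, THF, −78 °C; then sat. aq. NH4Cl
Reagents that add atoms: vinylmagnesium bromide C=C[Mg]Br
Why: Grignard 1,2-addition, for which at −78 °C the aldehyde is far more reactive than the C4 carbonyl (a vinylogous ester deactivated by O1 and the 5,7-alkoxy donors and shielded at C2), and the new carbinol centre forms racemic without control and is removed in step 7.

Step 7
Reactants: 10 rac-3-(2-hydroxybut-3-en-1-yl)-5,7,4'-triisopropoxyflavone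
Product: 11 3-(2-oxobut-3-en-1-yl)-5,7,4'-triisopropoxyflavone
Conditions: Dess–Martin periodinane, CH2Cl2, 0 °C to rt
Reagents that add atoms: none
Why: Dess–Martin oxidation, a neutral and non-aqueous method that should give the vinyl ketone without any base that could start Michael oligomerisation.

Step 8
Reactants: 11 3-(2-oxobut-3-en-1-yl)-5,7,4'-triisopropoxyflavone
Product: 12 (Z)-3-[2-(tert-butyldimethylsilyloxy)buta-1,3-dien-1-yl]-5,7,4'-triisopropoxyflavone
Conditions: TBSOTf (2.5 equiv), Et3N, CH2Cl2, −78 to 0 °C; cold aq. NaHCO3 quench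
Reagents that add atoms: tert-butyldimethylsilyl triflate CC(C)(C)[Si](C)(C)OS(=O)(=O)C(F)(F)F
Why: Soft enolisation with silyl triflate and tertiary amine, in which the C3–CH2 group is the only enolisable position and the enol ether should form with the bulky flavonyl group trans to the vinyl group to avoid allylic strain, which is the Z isomer; the excess TBSOTf covers reversible O-silylation of the flavone carbonyl, undone in the quench.

Step 9
Reactants: 13 2',6'-dihydroxy-4'-methoxyacetophenone
Product: 14 2'-hydroxy-6'-isopropoxy-4'-methoxyacetophenone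
Conditions: iPrBr (1.1 equiv), K2CO3, DMF, 50 °C
Reagents that add atoms: 2-bromopropane CC(C)Br
Why: Williamson ether synthesis, in which the OH left after the first alkylation is tied to the carbonyl by a hydrogen bond, so a slight excess of the sluggish secondary bromide should stop at the monoether.

Step 10
Reactants: 14 2'-hydroxy-6'-isopropoxy-4'-methoxyacetophenone
Product: 16 ethyl 5-isopropoxy-7-methoxy-4-oxo-4H-chromene-2-carboxylate, via diketo ester 15 (not isolated)
Conditions: (CO2Et)2, NaOEt, EtOH, reflux; then conc. HCl, EtOH, reflux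
Reagents that add atoms: diethyl oxalate CCOC(=O)C(=O)OCC
Why: Claisen condensation with the non-enolisable oxalate followed by acid cyclodehydration, the standard entry to 5-alkoxychromone-2-carboxylates, in which the phenol adds to the α-keto ester carbonyl and loss of water closes ring C of unit 1.

Step 11
Reactants: 16 ethyl 5-isopropoxy-7-methoxy-4-oxo-4H-chromene-2-carboxylate
Product: 17 2-(hydroxymethyl)-5-isopropoxy-7-methoxy-4H-chromen-4-one
Conditions: NaBH4, EtOH–THF, 0 °C
Reagents that add atoms: none
Why: Chemoselective borohydride reduction, in which the ester on the electron-poor C2 next to the ring oxygen is activated whereas the C4 carbonyl is a doubly donor-stabilised vinylogous ester, so the reaction should stop at the 2-hydroxymethylchromone.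

Step 12
Reactants: 17 2-(hydroxymethyl)-5-isopropoxy-7-methoxy-4H-chromen-4-one
Product: 18 5-isopropoxy-7-methoxy-4-oxo-4H-chromene-2-carbaldehyde
Conditions: Dess–Martin periodinane, CH2Cl2, rt
Reagents that add atoms: none
Why: Dess–Martin oxidation of the allylic-type primary alcohol, which stops at the aldehyde because no water is present to form a hydrate.

Step 13
Reactants: 18 5-isopropoxy-7-methoxy-4-oxo-4H-chromene-2-carbaldehyde
Product: 19 2-ethynyl-5-isopropoxy-7-methoxy-4H-chromen-4-one
Conditions: Me3SiCHN2, LiN(iPr)2, THF, −78 °C; then 18, −78 to 0 °C; sat. aq. NH4Cl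
Reagents that add atoms: (trimethylsilyl)diazomethane C[Si](C)(C)C=[N+]=[N-]
Why: Colvin rearrangement (the silyl variant of the Seyferth–Gilbert homologation), in which the lithiated diazo reagent adds to the aldehyde faster than to the pyranone, loss of silanolate and N2 gives an alkylidene carbene whose 1,2-hydrogen shift delivers the terminal alkyne, and the aprotic medium avoids the alkoxide addition to C2 or to the acceptor alkyne that a methanolic protocol would risk.

Step 14
Reactants: 12 (Z)-3-[2-(tert-butyldimethylsilyloxy)buta-1,3-dien-1-yl]-5,7,4'-triisopropoxyflavone; 19 2-ethynyl-5-isopropoxy-7-methoxy-4H-chromen-4-one (1.5 equiv)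
Product: 21 3-[2-(tert-butyldimethylsilyloxy)-5-(5-isopropoxy-7-methoxy-4-oxo-4H-chromen-2-yl)phenyl]-5,7-diisopropoxy-2-(4-isopropoxyphenyl)-4H-chromen-4-one, via cyclohexadiene adduct 20 (not isolated)
Conditions: toluene (1 M), BHT (cat.), sealed tube, 150 °C; cool to rt, DDQ (1.2 equiv)
Reagents that add atoms: none
Why: Proposed new method: the step should run as a thermal, concerted but asynchronous (4+2) cycloaddition in which the enol-ether β-carbon of 12 (largest HOMO coefficient, future C3') bonds in advance to the free alkyne terminus of 19 (the δ-position of the acceptor chain O=C4–C3=C2–C≡CH, largest LUMO coefficient, future C2') while the vinyl CH2 (future C6') closes onto the chromone-bearing alkyne carbon (future C1'). The closest known reaction type is the Diels–Alder reaction of 2-silyloxybuta-1,3-dienes with propiolates and ethynyl ketones followed by DDQ dehydrogenation to 4-silyloxyarenes, and what has not been shown is an alkyne that feels its carbonyl group only through the C2=C3 bond of a pyranone, nor a diene that carries a flavon-3-yl group. Ring B of unit 1 is the one ring closed, a six-membered carbocycle formed intermolecularly by suprafacial addition of the s-cis diene across one π-bond of the alkyne, which gives the 1,4-cyclohexadiene 20. Its single new stereocentre (C3') forms racemic, needs no control and disappears when DDQ takes hydride from a doubly allylic C–H bond and the silyloxy-stabilised cation loses a proton. The step needs regioselectivity (oxygen para to the chromone), secured because the silyloxy donor outweighs the merely conjugating flavonyl group and because the crowded diene end meets the unsubstituted alkyne carbon, and it needs site selectivity for the alkyne over the C2=C3 bond of 19, secured because that bond is trisubstituted and part of the stabilised pyranone. The Z enol ether holds the flavonyl group on the outer side of the s-cis diene, so that the reactive conformation is reachable, and it also rules out a 6π electrocyclisation with the C2=C3 bond of unit 2.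

Step 15
Reactants: 21 3-[2-(tert-butyldimethylsilyloxy)-5-(5-isopropoxy-7-methoxy-4-oxo-4H-chromen-2-yl)phenyl]-5,7-diisopropoxy-2-(4-isopropoxyphenyl)-4H-chromen-4-one
Product: 22 3-[2-hydroxy-5-(5-isopropoxy-7-methoxy-4-oxo-4H-chromen-2-yl)phenyl]-5,7-diisopropoxy-2-(4-isopropoxyphenyl)-4H-chromen-4-one
Conditions: TBAF, AcOH (1:1), THF, 0 °C
Reagents that add atoms: none
Why: Fluoride desilylation, made fast by the strong Si–F bond and the good aryloxide leaving group, with acetic acid buffering the phenoxide so that both pyranone rings are safe.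

Step 16
Reactants: 22 3-[2-hydroxy-5-(5-isopropoxy-7-methoxy-4-oxo-4H-chromen-2-yl)phenyl]-5,7-diisopropoxy-2-(4-isopropoxyphenyl)-4H-chromen-4-one
Product: 23 3-[2-hydroxy-5-(5-hydroxy-7-methoxy-4-oxo-4H-chromen-2-yl)phenyl]-5,7-dihydroxy-2-(4-hydroxyphenyl)-4H-chromen-4-one (target)
Conditions: BCl3 (12 equiv), CH2Cl2, −78 °C to rt; then MeOH–aq. HCl
Reagents that add atoms: none
Why: Lewis-acid ether cleavage, in which BCl3 binds the ether oxygens (first the two 5-O-isopropyl groups through chelation with C4=O) and chloride takes the secondary isopropyl group by an ionising pathway that is closed to the methyl group of the unchelated 7-OMe, so the four isopropyl ethers should fall and the methyl ether should stay.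

**Compound list**

1 | 2',4',6'-trihydroxyacetophenone | CC(=O)c1c(O)cc(O)cc1O | starting material
2 | 2'-hydroxy-4',6'-diisopropoxyacetophenone | CC(=O)c1c(O)cc(OC(C)C)cc1OC(C)C | intermediate
3 | 4-isopropoxybenzoic acid | CC(C)Oc1ccc(C(=O)O)cc1 | starting material
4 | 2-acetyl-3,5-diisopropoxyphenyl 4-isopropoxybenzoate | CC(=O)c1c(OC(=O)c2ccc(OC(C)C)cc2)cc(OC(C)C)cc1OC(C)C | intermediate
5 | 1-(2-hydroxy-4,6-diisopropoxyphenyl)-3-(4-isopropoxyphenyl)propane-1,3-dione | CC(C)Oc1ccc(C(=O)CC(=O)c2c(O)cc(OC(C)C)cc2OC(C)C)cc1 | intermediate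
6 | rac-2-allyl-1-(2-hydroxy-4,6-diisopropoxyphenyl)-3-(4-isopropoxyphenyl)propane-1,3-dione | C=CCC(C(=O)c1ccc(OC(C)C)cc1)C(=O)c1c(O)cc(OC(C)C)cc1OC(C)C | intermediate
7 | 3-allyl-5,7,4'-triisopropoxyflavone | C=CCc1c(-c2ccc(OC(C)C)cc2)oc2cc(OC(C)C)cc(OC(C)C)c2c1=O | intermediate
8 | rac-3-(2,3-dihydroxypropyl)-5,7,4'-triisopropoxyflavone | OCC(O)Cc1c(-c2ccc(OC(C)C)cc2)oc2cc(OC(C)C)cc(OC(C)C)c2c1=O | intermediate
9 | (5,7,4'-triisopropoxyflavon-3-yl)acetaldehyde | O=CCc1c(-c2ccc(OC(C)C)cc2)oc2cc(OC(C)C)cc(OC(C)C)c2c1=O | intermediate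
10 | rac-3-(2-hydroxybut-3-en-1-yl)-5,7,4'-triisopropoxyflavone | C=CC(O)Cc1c(-c2ccc(OC(C)C)cc2)oc2cc(OC(C)C)cc(OC(C)C)c2c1=O | intermediate
11 | 3-(2-oxobut-3-en-1-yl)-5,7,4'-triisopropoxyflavone | C=CC(=O)Cc1c(-c2ccc(OC(C)C)cc2)oc2cc(OC(C)C)cc(OC(C)C)c2c1=O | intermediate
12 | (Z)-3-[2-(tert-butyldimethylsilyloxy)buta-1,3-dien-1-yl]-5,7,4'-triisopropoxyflavone | C=C/C(O[Si](C)(C)C(C)(C)C)=C/c1c(-c2ccc(OC(C)C)cc2)oc2cc(OC(C)C)cc(OC(C)C)c2c1=O | intermediate
13 | 2',6'-dihydroxy-4'-methoxyacetophenone | COc1cc(O)c(C(C)=O)c(O)c1 | starting material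
14 | 2'-hydroxy-6'-isopropoxy-4'-methoxyacetophenone | COc1cc(O)c(C(C)=O)c(OC(C)C)c1 | intermediate
15 | ethyl 4-(2-hydroxy-6-isopropoxy-4-methoxyphenyl)-2,4-dioxobutanoate | CCOC(=O)C(=O)CC(=O)c1c(O)cc(OC)cc1OC(C)C | intermediate
16 | ethyl 5-isopropoxy-7-methoxy-4-oxo-4H-chromene-2-carboxylate | CCOC(=O)c1cc(=O)c2c(OC(C)C)cc(OC)cc2o1 | intermediate
17 | 2-(hydroxymethyl)-5-isopropoxy-7-methoxy-4H-chromen-4-one | OCc1cc(=O)c2c(OC(C)C)cc(OC)cc2o1 | intermediate
18 | 5-isopropoxy-7-methoxy-4-oxo-4H-chromene-2-carbaldehyde | O=Cc1cc(=O)c2c(OC(C)C)cc(OC)cc2o1 | intermediate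
19 | 2-ethynyl-5-isopropoxy-7-methoxy-4H-chromen-4-one | C#Cc1cc(=O)c2c(OC(C)C)cc(OC)cc2o1 | intermediate
20 | rac-3-[6-(tert-butyldimethylsilyloxy)-3-(5-isopropoxy-7-methoxy-4-oxo-4H-chromen-2-yl)cyclohexa-2,5-dien-1-yl]-5,7-diisopropoxy-2-(4-isopropoxyphenyl)-4H-chromen-4-one | COc1cc(OC(C)C)c2c(=O)cc(C3=CC(c4c(-c5ccc(OC(C)C)cc5)oc5cc(OC(C)C)cc(OC(C)C)c5c4=O)C(O[Si](C)(C)C(C)(C)C)=CC3)oc2c1 | intermediate
21 | 3-[2-(tert-butyldimethylsilyloxy)-5-(5-isopropoxy-7-methoxy-4-oxo-4H-chromen-2-yl)phenyl]-5,7-diisopropoxy-2-(4-isopropoxyphenyl)-4H-chromen-4-one | COc1cc(OC(C)C)c2c(=O)cc(-c3ccc(O[Si](C)(C)C(C)(C)C)c(-c4c(-c5ccc(OC(C)C)cc5)oc5cc(OC(C)C)cc(OC(C)C)c5c4=O)c3)oc2c1 | intermediate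
22 | 3-[2-hydroxy-5-(5-isopropoxy-7-methoxy-4-oxo-4H-chromen-2-yl)phenyl]-5,7-diisopropoxy-2-(4-isopropoxyphenyl)-4H-chromen-4-one | COc1cc(OC(C)C)c2c(=O)cc(-c3ccc(O)c(-c4c(-c5ccc(OC(C)C)cc5)oc5cc(OC(C)C)cc(OC(C)C)c5c4=O)c3)oc2c1 | intermediate
23 | 3-[2-hydroxy-5-(5-hydroxy-7-methoxy-4-oxo-4H-chromen-2-yl)phenyl]-5,7-dihydroxy-2-(4-hydroxyphenyl)-4H-chromen-4-one | COc1cc(O)c2c(=O)cc(-c3ccc(O)c(-c4c(-c5ccc(O)cc5)oc5cc(O)cc(O)c5c4=O)c3)oc2c1 | target

**Step count**

- Total step count: 16 (8 for the diene, 5 for the alkyne, 3 after the union).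
- Longest linear sequence: 11 (steps 1–8 and 14–16).

**Steps most likely to fail**

(a) Step 14, which bears the label.
- What may go wrong: the alkyne is activated only vinylogously, so cycloaddition may be slower than thermal desilylation or oligomerisation of the partners. The conjugating flavonyl group may also erode the para orientation.
- Fallback: it uses known chemistry and sets out from 12 and 14.
- Heating 12 with methyl propiolate (toluene, 110 °C), a directly activated alkyne of the kind long used with 2-silyloxydienes, should give methyl 4-(tert-butyldimethylsilyloxy)-3-(5,7,4'-triisopropoxyflavon-3-yl)cyclohexa-1,4-diene-1-carboxylate F1.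
- DDQ aromatises this in the flask to methyl 4-(tert-butyldimethylsilyloxy)-3-(5,7,4'-triisopropoxyflavon-3-yl)benzoate F2.
- Claisen condensation of F2 with the dilithium salt of 14 (LiN(SiMe3)2, THF, −78 °C to rt) should give 1-(2-hydroxy-6-isopropoxy-4-methoxyphenyl)-3-[4-(tert-butyldimethylsilyloxy)-3-(5,7,4'-triisopropoxyflavon-3-yl)phenyl]propane-1,3-dione F3.
- Cyclodehydration (p-TsOH, toluene, 110 °C) closes ring C of unit 1 and comes back to the route at 21. Loss of the silyl group on the way would only anticipate step 15.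
- Ring B is still made by cycloaddition, but ring C of unit 1 is built after it, so steps 10–13 are no longer needed.

(b) Step 13.
- What may go wrong: the lithiated diazo reagent or the released silanolate may attack C2 of the pyranone and open the ring. Surplus diazo compound may also undergo dipolar addition to the acceptor alkyne once it has formed.
- Fallback: it sets out from 18.
- Ramirez olefination (CBr4, PPh3, CH2Cl2, 0 °C) should give 2-(2,2-dibromovinyl)-5-isopropoxy-7-methoxy-4H-chromen-4-one F4.
- Selective hydrogenolysis of the C–Br bond trans to the chromone (Bu3SnH, Pd(PPh3)4 cat., toluene, rt) should give (Z)-2-(2-bromovinyl)-5-isopropoxy-7-methoxy-4H-chromen-4-one F5.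
- Anti elimination of HBr with DBU (MeCN, rt) comes back to the route at 19. No carbanion and no diazo compound meets the pyranone on this path.

(c) Step 8.
- What may go wrong: amine-triggered Michael oligomerisation may consume the vinyl ketone before it is silylated. Geometrical control of the enol ether may also be incomplete, and only the Z isomer can reach the reactive s-cis shape.
- Fallback: it sets out from 11 and keeps the vinyl group masked during the enolisation.
- Conjugate addition of benzeneselenolate (PhSeSePh, NaBH4, EtOH, then AcOH, 0 °C) should give 3-[2-oxo-4-(phenylselanyl)butyl]-5,7,4'-triisopropoxyflavone F6.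
- TBSOTf and Et3N then silylate toward the more acidic, flavone-conjugated CH2 group to give (Z)-3-[2-(tert-butyldimethylsilyloxy)-4-(phenylselanyl)but-1-en-1-yl]-5,7,4'-triisopropoxyflavone F7.
- Oxidation at selenium (mCPBA, 1 equiv, CH2Cl2, −78 °C, then iPr2NH) gives the selenoxide of that enol ether F8. Its syn elimination on warming unveils the vinyl group and comes back to the route at 12.

**Further compounds**

F1 | step 14 | methyl 4-(tert-butyldimethylsilyloxy)-3-(5,7,4'-triisopropoxyflavon-3-yl)cyclohexa-1,4-diene-1-carboxylate (racemic) | COC(=O)C1=CC(c2c(-c3ccc(OC(C)C)cc3)oc3cc(OC(C)C)cc(OC(C)C)c3c2=O)C(O[Si](C)(C)C(C)(C)C)=CC1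
F2 | step 14 | methyl 4-(tert-butyldimethylsilyloxy)-3-(5,7,4'-triisopropoxyflavon-3-yl)benzoate | COC(=O)c1ccc(O[Si](C)(C)C(C)(C)C)c(-c2c(-c3ccc(OC(C)C)cc3)oc3cc(OC(C)C)cc(OC(C)C)c3c2=O)c1
F3 | step 14 | 1-(2-hydroxy-6-isopropoxy-4-methoxyphenyl)-3-[4-(tert-butyldimethylsilyloxy)-3-(5,7,4'-triisopropoxyflavon-3-yl)phenyl]propane-1,3-dione | COc1cc(O)c(C(=O)CC(=O)c2ccc(O[Si](C)(C)C(C)(C)C)c(-c3c(-c4ccc(OC(C)C)cc4)oc4cc(OC(C)C)cc(OC(C)C)c4c3=O)c2)c(OC(C)C)c1
F4 | step 13 | 2-(2,2-dibromovinyl)-5-isopropoxy-7-methoxy-4H-chromen-4-one | BrC(Br)=Cc1cc(=O)c2c(OC(C)C)cc(OC)cc2o1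
F5 | step 13 | (Z)-2-(2-bromovinyl)-5-isopropoxy-7-methoxy-4H-chromen-4-one | Br/C=C\c1cc(=O)c2c(OC(C)C)cc(OC)cc2o1
F6 | step 8 | 3-[2-oxo-4-(phenylselanyl)butyl]-5,7,4'-triisopropoxyflavone | O=C(CC[Se]c1ccccc1)Cc1c(-c2ccc(OC(C)C)cc2)oc2cc(OC(C)C)cc(OC(C)C)c2c1=O
F7 | step 8 | (Z)-3-[2-(tert-butyldimethylsilyloxy)-4-(phenylselanyl)but-1-en-1-yl]-5,7,4'-triisopropoxyflavone | c1ccccc1[Se]CC/C(O[Si](C)(C)C(C)(C)C)=C/c1c(-c2ccc(OC(C)C)cc2)oc2cc(OC(C)C)cc(OC(C)C)c2c1=O
F8 | step 8 | (Z)-3-[2-(tert-butyldimethylsilyloxy)-4-(phenylseleninyl)but-1-en-1-yl]-5,7,4'-triisopropoxyflavone | O=[Se](CC/C(O[Si](C)(C)C(C)(C)C)=C/c1c(-c2ccc(OC(C)C)cc2)oc2cc(OC(C)C)cc(OC(C)C)c2c1=O)c1ccccc1
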